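The constants could wait; the plateaus came first.

| setting | gamma | epsilon | theta | alpha | summer | autumn | dusk | dawn |
|---|---|---|---|---|---|---|---|---|
| substrate | 0.050 M | 0.025 M | 0.10 M | 0.050 M | 0.050 M | 0.050 M (fed, over 2.40 min) | 0.050 M | 0.050 M |
| reagent | 0.20 M | 0.20 M | 0.20 M | 0.30 M | 0.200 M | 0.200 M | 0.200 M | 0.200 M |
| remark | run made earlier | run made earlier | run made earlier | run made earlier | a single well-mixed tank run continuously and read at steady state, 3.0 min in it on average | a stirred flask in which substrate is dosed at a steady rate over 2.40 min without added volume, worked up at 3.0 min | a closed flask charged with all of it at once and left for 3.0 min | one stirred flow tank at steady state, fed with the mixture as stated, mean residence time 15.0 min |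
| time |  |  |  |  |  | 3.0 min | 3.0 min |  |

gamma run (percent of the substrate charged)

| time / min | target / % | side product A / % |
|---|---|---|
| 0.417 | 16.2 | 0.3 |
| 1.00 | 22.7 | 2.6 |
| 2.00 | 24.6 | 4.7 |
| 3.00 | 25.3 | 7.2 |

epsilon run (percent of the substrate charged)

| time / s | target / % | side product A / % |
|---|---|---|
| 10.0 | 8.2 | 0.3 |
| 20.0 | 14.3 | 0.6 |
| 50.0 | 21.8 | 1.9 |
| 120 | 24.9 | 5.5 |

theta run (percent of the substrate charged)

| time / s | target / % | side product A / % |
|---|---|---|
| 25.0 | 16.0 | 0.5 |
| 50.0 | 21.3 | 1.8 |
| 80.0 | 23.3 | 3.1 |
| 120 | 23.6 | 4.9 |

alpha run (percent of the substrate charged)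

| time / s | target / % | side product A / % |
|---|---|---|
| 25.0 | 23.1 | 0.3 |
| 50.0 | 30.4 | 1.7 |
| 80.0 | 32.8 | 2.3 |
| 120 | 33.0 | 4.6 |

(readings scatter by 0.3 percentage points)

- the stated concentrations are those of everything mixed, before any reaction; amounts are the same in each set-up
- the feed brings no volume worth counting
- the earlier runs were made in a closed, stirred flask

1. the set-up with the highest share of target in all that became target or side product A or side product B, at the outlet or at the end ("none" if the first two lie within 2 percentage points) (summer / autumn / dusk / dawn / none)
2. share of target in all that became target or side product A or side product B, at the outlet or at the end, summer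
3. share of target in all that became target or side product A or side product B, at the outlet or at the end, autumn
4. share of target in all that became target or side product A or side product B, at the outlet or at the end, dusk
5. share of target in all that became target or side product A or side product B, at the outlet or at the end, dawn

1. Gamma and alpha looked nearly alike, with the same substrate, 0.050 M, but reagent at 0.20 M against 0.30 M. Gamma's target levelled near 25.3% and alpha's near 33.0%. Alpha ended higher because it held more reagent. Epsilon and theta, at 0.025 M and 0.10 M of substrate, read 24.9% and 23.6%, so substrate level moved the plateau little.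

2. I read this as a race: substrate leaves by two branches, and one of them takes reagent. Target over the rest of the substrate at the plateau, per molar of reagent, gave 1.69 M⁻¹ in gamma and 1.64 M⁻¹ in alpha. I called their mean, 1.67 M⁻¹, the branch ratio, a selectivity factor.

3. At 0.200 M of reagent, that ratio gave an end share of target of 25.0%.

4. But the share asked is taken at a set time, or at a tank's outlet. Between 2.00 min and 3.00 min, gamma's side product A rose from 4.7% to 7.2% while target went from 24.6% to 25.3%. An unread 67.5% remained, and it need not be finished product. Dusk repeats gamma's charge and time, so I put its share between 25.3%, with that gap finished as side product B, and 77.8%, with none of it finished. I expected autumn above dusk, since its substrate arrives up to 2.40 min into 3.0 min, and dawn nearest the low end, at 15.0 min.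

5. The forecast gave 24.3% for summer, 24.8% for autumn, 24.8% for dusk, 24.2% for dawn, and best none: “so no real winner”.

6. The flasks gave 54.6% for summer, 68.7% for autumn, 55.6% for dusk and 31.7% for dawn, so the best was autumn.

    substrate + reagent → target (k = 0.0535 M⁻¹ s⁻¹)
    reagent + intermediate B → side product B (k = 0.0303 M⁻¹ s⁻¹)
    intermediate A ⇌ intermediate B (K = 0.370, k = 0.0131 s⁻¹)
    intermediate A → side product A (k = 9.46 × 10⁻⁴ s⁻¹)
    substrate → intermediate A (k = 0.0313 s⁻¹)

At 3.00 min, autumn still held 47.2% as intermediate A and 14.2% as intermediate B, neither counted in the share. Left until 30.0 min, autumn's share came to 25.4%, against the 25.0% from the branch ratio.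

7. For a further flask, dosed like autumn with 0.80 M of reagent, the branch ratio gave an end share of target of 57.2%. Computed, it held 56.9% of target at 3.00 min, and its share stood at 79.7%, with 22.7% still intermediate A.

(Readings and results are calculated for an exercise; scatter was added.)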